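**Retrosynthetic overview**
1. 9 ⇒ 7: C6–OMe bond, made by a reagent-controlled, desymmetrising oxidative dearomatisation of an achiral, mirror-symmetric arene; the only stereocentre is set in the last step.
2. 7 ⇒ 5 + 2 × 6: the two aryl C–prenyl bonds.
3. 5 ⇒ 4: C1–C6 bond of a linear tetraketide ester (Claisen cyclisation). This is the only ring formed in the route: the six-membered carbocycle, made aromatic first and dearomatised last. The phenyl ring is bought.
4. 4 ⇒ 3 ⇒ 1 + 2: the tetraketide is carried as a 2-pyranone, assembled by C-acylation of triacetic acid lactone.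

Assumption: the target is the (6R) enantiomer, drawn as one tautomer of an enolised β-triketone; the chiral iodane of step 4 is a separately prepared, recoverable reagent, and because its sense of induction on this substrate is unknown, whichever enantiomer delivers (6R), as judged from a first run, is used.

**Step 1**
Reactants: 1 4-hydroxy-6-methyl-2H-pyran-2-one (triacetic acid lactone); 2 methyl 3-phenylpropanoate
Product: 3 4-hydroxy-6-(2-oxo-4-phenylbutyl)-2H-pyran-2-one
Conditions: 1 (2.0 equiv), LDA (4.0 equiv), THF, −78 °C, 1 h; then 2 (1.0 equiv), −78 → 0 °C; aq HCl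
Reagents that add atoms: none
Why: Claisen condensation (C-acylation) of the O,C-dianion of 1, which reacts at the exocyclic 6-CH2 carbanion (last formed, most nucleophilic), the second equivalent of dianion taking up the acidic proton of the product; no stereocentre is formed.

**Step 2**
Reactants: 3 4-hydroxy-6-(2-oxo-4-phenylbutyl)-2H-pyran-2-one
Product: 5 1-(2,4,6-trihydroxyphenyl)-3-phenylpropan-1-one, via tetraketide methyl ester 4 (not isolated)
Conditions: Mg(OMe)2 (4 equiv), MeOH, reflux, 16 h; then 1 M HCl
Reagents that add atoms: none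
Why: Methoxide opens the lactone to the Mg-chelated tetraketide ester 4 (its OMe comes from the solvent and is expelled again), whose C6 enolate attacks the ester carbon in a polyketide-type intramolecular Claisen (Dieckmann) condensation, the non-aqueous Mg chelate disfavouring the competing C2→C7 aldol closure to a resorcylate, and the cyclic triketone enolises to the arene; no stereocentre.

**Step 3**
Reactants: 5 1-(2,4,6-trihydroxyphenyl)-3-phenylpropan-1-one; 6 1-bromo-3-methylbut-2-ene (prenyl bromide, 2.1 equiv)
Product: 7 1-[2,4,6-trihydroxy-3,5-bis(3-methylbut-2-en-1-yl)phenyl]-3-phenylpropan-1-one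
Conditions: 10% aq KOH (3 equiv), 0 °C, 2 h; then aq HCl
Reagents that add atoms: none
Why: Base-mediated double C-prenylation (SN2 alkylation of the ambident phloroglucinolate at its two free, equivalent ring carbons, water hydrogen-bonding the phenoxide oxygens and so favouring C- over O-alkylation), the chemical counterpart of the two aromatic prenyl transfers; 7 is achiral.

**Step 4**
Reactants: 7 1-[2,4,6-trihydroxy-3,5-bis(3-methylbut-2-en-1-yl)phenyl]-3-phenylpropan-1-one
Product: 9 (6R)-3,5-dihydroxy-6-methoxy-4,6-bis(3-methylbut-2-en-1-yl)-2-(3-phenylpropanoyl)cyclohexa-2,4-dien-1-one (helihumulone), via aryloxy-λ3-iodane 8 (not isolated)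
Conditions: C2-symmetric ArI(OAc)2 [Ar = 2,6-bis{1-(mesitylcarbamoyl)ethoxy}phenyl] (1.05 equiv, enantiomer selected for 6R), CH2Cl2/MeOH 4:1, −60 → −30 °C
Reagents that add atoms: methanol, CO
Why: Proposed new method: the non-chelated, most acidic 4-OH of 7 (it lies on the mirror plane of the substrate) exchanges for acetate at iodine to give 8, and methanol then adds SN2′-like to one of the two homotopic prenyl-bearing ortho carbons as the aryl iodide leaves (the acyl-bearing para carbon is deactivated), the C2-symmetric lactamide arms shielding one ortho carbon and face so that C6 is set as (R) by reagent control; closest known reaction types are the chiral aryl-λ3-iodane mediated enantioselective dearomatisation of phenols (oxidative spirolactonisation, hydroxylative dearomatisation) and the racemic PhI(OAc)2/MeOH synthesis of ortho-quinol ethers.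

**Compound list**
1 | 4-hydroxy-6-methyl-2H-pyran-2-one (triacetic acid lactone) | CC1=CC(O)=CC(=O)O1 | starting material
2 | methyl 3-phenylpropanoate | COC(=O)CCc1ccccc1 | starting material
3 | 4-hydroxy-6-(2-oxo-4-phenylbutyl)-2H-pyran-2-one | O=C(CCc1ccccc1)CC1=CC(O)=CC(=O)O1 | intermediate
4 | methyl 3,5,7-trioxo-9-phenylnonanoate (tetraketide methyl ester) | COC(=O)CC(=O)CC(=O)CC(=O)CCc1ccccc1 | intermediate (not isolated)
5 | 1-(2,4,6-trihydroxyphenyl)-3-phenylpropan-1-one | O=C(CCc1ccccc1)c1c(O)cc(O)cc1O | intermediate
6 | 1-bromo-3-methylbut-2-ene (prenyl bromide) | CC(C)=CCBr | starting material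
7 | 1-[2,4,6-trihydroxy-3,5-bis(3-methylbut-2-en-1-yl)phenyl]-3-phenylpropan-1-one | CC(C)=CCc1c(O)c(CC=C(C)C)c(O)c(C(=O)CCc2ccccc2)c1O | intermediate
8 | acetoxy{2,6-bis[1-(mesitylcarbamoyl)ethoxy]phenyl}[3,5-dihydroxy-2,6-bis(3-methylbut-2-en-1-yl)-4-(3-phenylpropanoyl)phenoxy]-λ3-iodane (one enantiomer; the SMILES omits the configuration of the lactamide arms) | CC(C)=CCc1c(OI(OC(C)=O)c2c(OC(C)C(=O)Nc3c(C)cc(C)cc3C)cccc2OC(C)C(=O)Nc2c(C)cc(C)cc2C)c(CC=C(C)C)c(O)c(C(=O)CCc2ccccc2)c1O | intermediate (not isolated)
9 | (6R)-3,5-dihydroxy-6-methoxy-4,6-bis(3-methylbut-2-en-1-yl)-2-(3-phenylpropanoyl)cyclohexa-2,4-dien-1-one (helihumulone) | CO[C@@]1(CC=C(C)C)C(=O)C(C(=O)CCc2ccccc2)=C(O)C(CC=C(C)C)=C1O | target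

**Total step count:** 4. **Longest linear sequence:** 4 steps (1 → 3 → 5 → 7 → 9).

**Steps most likely to fail, with fallbacks**

Step 4 is the most likely to fail. A free phenoxenium ion would erode the ee, and the electron-rich product or the prenyl groups may react further. The fallback sets out from 7 and comes back at 9. Compound 7 is oxidised with achiral PhI(OAc)2 (1.0 equiv) in MeOH at −20 °C through acetoxy(phenyl)[3,5-dihydroxy-2,6-bis(3-methylbut-2-en-1-yl)-4-(3-phenylpropanoyl)phenoxy]-λ3-iodane F1 (not isolated) to racemic helihumulone F2. The racemate is then resolved by preparative chiral SFC (amylose tris(3,5-dimethylphenylcarbamate) phase, CO2/MeOH with 0.1% formic acid) to give 9. The stereocentre is then obtained by separation instead of by reagent control.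

Step 2 is the next most likely to fail. The tetraketide may close by aldol condensation to a resorcylate, or be cleaved by retro-Claisen reaction. The fallback sets out from 3 and comes back at 5. Compound 3 is O-methylated (Me2SO4, K2CO3, acetone) to 4-methoxy-6-(2-oxo-4-phenylbutyl)-2H-pyran-2-one F3. Mg(OMe)2 in MeOH opens this to methyl (2E)-3-methoxy-5,7-dioxo-9-phenylnon-2-enoate F4 (not isolated). In F4 the C3 carbonyl is masked as an enol ether, so C2 can no longer act as the aldol donor and only the Claisen closure remains. That closure gives 1-(2,6-dihydroxy-4-methoxyphenyl)-3-phenylpropan-1-one F5, and BBr3 (CH2Cl2, −78 → 0 °C) cleaves the aryl methyl ether to give 5.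

Step 3 is the third. Alkylation of the phenoxide can give mono-, tri- (geminal) and O-prenylated mixtures. The fallback sets out from 5 and comes back at 7. Compound 5 is prenylated as the neutral phenol by Friedel–Crafts alkylation with 2-methylbut-3-en-2-ol (1.1 equiv) and BF3·OEt2 in dioxane at rt; with no phenoxide present there is no O-alkylation and no geminal dialkylation. This gives 1-[2,4,6-trihydroxy-3-(3-methylbut-2-en-1-yl)phenyl]-3-phenylpropan-1-one F6, which is isolated and prenylated a second time under the same Friedel–Crafts conditions to give 7.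

**Further compounds**
F1 | step 4 | acetoxy(phenyl)[3,5-dihydroxy-2,6-bis(3-methylbut-2-en-1-yl)-4-(3-phenylpropanoyl)phenoxy]-λ3-iodane | CC(C)=CCc1c(OI(OC(C)=O)c2ccccc2)c(CC=C(C)C)c(O)c(C(=O)CCc2ccccc2)c1O
F2 | step 4 | racemic helihumulone | COC1(CC=C(C)C)C(=O)C(C(=O)CCc2ccccc2)=C(O)C(CC=C(C)C)=C1O
F3 | step 2 | 4-methoxy-6-(2-oxo-4-phenylbutyl)-2H-pyran-2-one | COC1=CC(=O)OC(CC(=O)CCc2ccccc2)=C1
F4 | step 2 | methyl (2E)-3-methoxy-5,7-dioxo-9-phenylnon-2-enoate | COC(=O)/C=C(/OC)CC(=O)CC(=O)CCc1ccccc1
F5 | step 2 | 1-(2,6-dihydroxy-4-methoxyphenyl)-3-phenylpropan-1-one | COc1cc(O)c(C(=O)CCc2ccccc2)c(O)c1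
F6 | step 3 | 1-[2,4,6-trihydroxy-3-(3-methylbut-2-en-1-yl)phenyl]-3-phenylpropan-1-one | CC(C)=CCc1c(O)cc(O)c(C(=O)CCc2ccccc2)c1O
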